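**Plan**
- Cuts: (a) the diketone C–C bond between the central CH2 and the carbonyl on the prenylphenol side (crossed Claisen condensation of acetylchromene 6 with ester 10); (b) the pyran O1–C2 bond, traced back to 2-isopropenyl-2,3-dihydrobenzofuran 4, in which O1 sits one carbon earlier; (c) the aryl–C and O–C bonds of that dihydrofuran (iodophenol 2 + isoprene); (d) the aryl–prenyl bond (Stille).
- Forward order: the dihydrofuran ring is made first (step 2) and enlarged to the 2,2-dimethyl-2H-pyran ring (step 3); the two arenes are then joined through the diketone (step 6) and the silyl ether is removed (step 7).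
- Enabling feature: in 4 the ring bond O1–C2 is an allylic aryl ether bond (C2 bears the isopropenyl group), O1 is para to the acetyl group and C3 is a benzylic CH2. Pd(0) ionisation, relay of a C3 hydrogen to the terminal =CH2 and re-closure of O1 on the former isopropenyl carbon turn the ring O1–C2–C3–C3a–C7a into the pyran O1–CMe2–CH=CH–C4a–C8a.
- Stereochemistry: the target has no stereocentre; C2 of 4 is racemic and is lost in step 3; the C3=C4 bond is cis by ring constraint.

Key step: step 3

Remark: the target has no stereogenic element, so no enantiomer exists and the constitution alone is the goal; the 1,3-diketone is drawn in the diketo form, the chelated keto–enol tautomer being the same compound.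

**Route**

Step 1
Reactants: 1 2,4-dihydroxyacetophenone
Product: 2 1-(2,4-dihydroxy-5-iodophenyl)ethanone
Conditions: ICl (1.05 equiv), AcOH, rt
Reagents that add atoms: iodine monochloride, ClI
Why: Electrophilic aromatic iodination should go to C5, which is para to the 2-OH and ortho to the 4-OH and less hindered than C3 between the two hydroxyls.

Step 2
Reactants: 2 1-(2,4-dihydroxy-5-iodophenyl)ethanone; 3 isoprene
Product: 4 rac-1-[6-hydroxy-2-(prop-1-en-2-yl)-2,3-dihydro-1-benzofuran-5-yl]ethanone
Conditions: Pd(OAc)2 (5 mol %), n-Bu4NCl, Na2CO3, DMF, 80 °C, sealed tube, isoprene in excess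
Reagents that add atoms: none
Why: Larock-type Pd-catalysed heteroannulation of a 1,3-diene, in which the aryl–Pd adds to the unsubstituted vinyl terminus of isoprene and the phenoxide ortho to the former iodide closes the five-membered ring on the internal π-allyl terminus; C2 forms as a racemate, which is sufficient because the centre is lost in step 3.

Step 3
Reactants: 4 rac-1-[6-hydroxy-2-(prop-1-en-2-yl)-2,3-dihydro-1-benzofuran-5-yl]ethanone
Product: 6 1-(7-hydroxy-2,2-dimethyl-2H-chromen-6-yl)ethanone, via 1-{2,4-dihydroxy-5-[(1E)-3-methylbuta-1,3-dien-1-yl]phenyl}ethanone 5 (not isolated)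
Conditions: Pd2(dba)3 (2.5 mol %), PPh3 (10 mol %), PhCO2H (20 mol %), 1,4-dioxane, 100 °C, Ar
Reagents that add atoms: none
Why: Proposed new method: Pd(0) ionises the allylic C2–O1 bond of the dihydrofuran (leaving group: a para-acetyl phenoxide) to an η3-(1-benzyl-2-methylallyl)palladium phenoxide, β-hydride elimination of a benzylic hydrogen through the σ-allyl form gives dienylphenol 5 and Pd–H, and re-insertion of the diene with hydride delivery to the terminal CH2 turns that carbon into the second methyl group and gives the η3-(1-aryl-3,3-dimethylallyl) complex. The tethered phenoxide can reach only the CMe2 terminus of this allyl (the benzylic terminus would require a four-membered ring), so C–O bond formation closes the pyran ring by a 6-endo allylic etherification; the net result is a 1,2-shift of O1 from the ring carbon to the former isopropenyl carbon, a five- to six-membered ring expansion. The closest known reaction types are the Tsuji–Trost ionisation of allyl aryl ethers with Pd-catalysed 1,4-elimination to 1,3-dienes, the Pd(0)/carboxylic acid hydroalkoxylation of 1,3-dienes, and the O-allylation of phenols at the tertiary terminus of prenyl-type π-allyl complexes. No stereocentre is formed: the racemic C2 centre of 4 disappears and the new C3=C4 bond is cis by ring constraint. The step needs selectivity among the reversible closures (back to 4, to a 2,5-dihydro-1-benzoxepine, or to 6), and 6 should accumulate because its styrene-type conjugated double bond and tertiary C–O bond make it the most stable and least readily re-ionised isomer. A strong Brønsted acid is avoided because protonation of the isopropenyl group would lead by hydride shift to the aromatic 2-isopropylbenzofuran; the chelated OH/acetyl pair is a spectator and only the oxygen para to the acetyl group is tethered to the allyl unit.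

Step 4
Reactants: 7 methyl 4-hydroxy-3-iodobenzoate
Product: 8 methyl 4-[(tert-butyldimethylsilyl)oxy]-3-iodobenzoate
Conditions: TBSCl (1.1 equiv), imidazole (2.2 equiv), DMF, rt
Reagents that add atoms: tert-butyldimethylsilyl chloride, CC(C)(C)[Si](C)(C)Cl
Why: Standard O-silylation of a phenol gives a protecting group that survives the Stille coupling and amide base and can be removed at the end without acid.

Step 5
Reactants: 8 methyl 4-[(tert-butyldimethylsilyl)oxy]-3-iodobenzoate; 9 tributyl(3-methylbut-2-en-1-yl)stannane
Product: 10 methyl 4-[(tert-butyldimethylsilyl)oxy]-3-(3-methylbut-2-en-1-yl)benzoate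
Conditions: Pd(PPh3)4 (5 mol %), DMF, 90 °C
Reagents that add atoms: none
Why: Stille coupling of an aryl iodide with a prenylstannane should transfer the prenyl group with its linear connectivity, with ester and silyl ether inert under the neutral conditions.

Step 6
Reactants: 6 1-(7-hydroxy-2,2-dimethyl-2H-chromen-6-yl)ethanone; 10 methyl 4-[(tert-butyldimethylsilyl)oxy]-3-(3-methylbut-2-en-1-yl)benzoate
Product: 11 1-{4-[(tert-butyldimethylsilyl)oxy]-3-(3-methylbut-2-en-1-yl)phenyl}-3-(7-hydroxy-2,2-dimethyl-2H-chromen-6-yl)propane-1,3-dione
Conditions: LiHMDS (3.3 equiv), THF, −78 °C to rt; then aq NH4Cl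
Reagents that add atoms: none
Why: Crossed Claisen condensation, in which the dilithio phenoxide–enolate of the o-hydroxyacetophenone is C-acylated by the non-enolisable ester and the diketone is held as its lithium enolate until the mild quench, which also avoids acid-induced flavone closure.

Step 7
Reactants: 11 1-{4-[(tert-butyldimethylsilyl)oxy]-3-(3-methylbut-2-en-1-yl)phenyl}-3-(7-hydroxy-2,2-dimethyl-2H-chromen-6-yl)propane-1,3-dione
Product: 12 Glyinflanin C
Conditions: TBAF (1.1 equiv), AcOH (1.1 equiv), THF, 0 °C
Reagents that add atoms: none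
Why: Buffered fluoride cleavage of an aryl silyl ether frees the phenol without acid, so the o-prenylphenol does not cyclise to a chroman and the o-hydroxy diketone does not close to a flavone.

**Compound list**
1 | 1-(2,4-dihydroxyphenyl)ethanone (2,4-dihydroxyacetophenone) | CC(=O)c1ccc(O)cc1O | starting material
2 | 1-(2,4-dihydroxy-5-iodophenyl)ethanone | CC(=O)c1cc(I)c(O)cc1O | intermediate
3 | isoprene (2-methylbuta-1,3-diene) | CC(=C)C=C | starting material
4 | rac-1-[6-hydroxy-2-(prop-1-en-2-yl)-2,3-dihydro-1-benzofuran-5-yl]ethanone (racemate) | CC(=O)c1cc2CC(C(C)=C)Oc2cc1O | intermediate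
5 | 1-{2,4-dihydroxy-5-[(1E)-3-methylbuta-1,3-dien-1-yl]phenyl}ethanone | CC(=O)c1cc(/C=C/C(C)=C)c(O)cc1O | intermediate
6 | 1-(7-hydroxy-2,2-dimethyl-2H-chromen-6-yl)ethanone | CC(=O)c1cc2C=CC(C)(C)Oc2cc1O | intermediate
7 | methyl 4-hydroxy-3-iodobenzoate | COC(=O)c1ccc(O)c(I)c1 | starting material
8 | methyl 4-[(tert-butyldimethylsilyl)oxy]-3-iodobenzoate | COC(=O)c1ccc(O[Si](C)(C)C(C)(C)C)c(I)c1 | intermediate
9 | tributyl(3-methylbut-2-en-1-yl)stannane | CCCC[Sn](CCCC)(CCCC)CC=C(C)C | starting material
10 | methyl 4-[(tert-butyldimethylsilyl)oxy]-3-(3-methylbut-2-en-1-yl)benzoate | COC(=O)c1ccc(O[Si](C)(C)C(C)(C)C)c(CC=C(C)C)c1 | intermediate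
11 | 1-{4-[(tert-butyldimethylsilyl)oxy]-3-(3-methylbut-2-en-1-yl)phenyl}-3-(7-hydroxy-2,2-dimethyl-2H-chromen-6-yl)propane-1,3-dione | CC(C)=CCc1cc(C(=O)CC(=O)c2cc3C=CC(C)(C)Oc3cc2O)ccc1O[Si](C)(C)C(C)(C)C | intermediate
12 | Glyinflanin C, 1-[4-hydroxy-3-(3-methylbut-2-en-1-yl)phenyl]-3-(7-hydroxy-2,2-dimethyl-2H-chromen-6-yl)propane-1,3-dione | CC(C)=CCc1cc(C(=O)CC(=O)c2cc3c(cc2O)OC(C)(C)C=C3)ccc1O | target

**Totals and risks**
Total steps: 7. Longest linear sequence: 5 steps (1, 2, 3, 6, 7).

Steps most likely to fail:

1. Step 3. The allylpalladium phenoxide may only re-close to the five-membered ring, the sequence may stall after β-hydride elimination, or double-bond migration towards the ring oxygen followed by aromatisation may take over. The fallback uses known chemistry, sets out from 2 and returns at 6. A Heck reaction of 2 with 2-methylbut-3-en-2-ol (Pd(OAc)2, n-Bu4NCl, NaHCO3, DMF, 80 °C) should give (E)-1-[2,4-dihydroxy-5-(3-hydroxy-3-methylbut-1-en-1-yl)phenyl]ethanone F1. Acid-catalysed cyclodehydration of F1 (PPTS, toluene, 80 °C) through the aryl-stabilised allyl cation, which can rotate to the cis geometry, should close the pyran ring on the tertiary carbon and give 6.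

2. Step 2. Isoprene may insert with the opposite regiochemistry, or β-hydride elimination to an open Heck diene may precede C–O ring closure. The fallback sets out from 2 and returns at 4. Stille coupling of 2 with stannane 9 (Pd(PPh3)4, DMF, 90 °C) should give 1-[2,4-dihydroxy-5-(3-methylbut-2-en-1-yl)phenyl]ethanone F2. Aerobic Pd(II) oxidative cyclisation of F2 (Pd(TFA)2, pyridine, Na2CO3, 3 Å sieves, O2, toluene, 80 °C) by 5-exo oxypalladation and β-hydride elimination into a methyl group should give 4. Any 6-endo product of this cyclisation is 6 itself and serves the route equally.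

3. Step 6. Acylation of the dilithiated ketone by the electron-rich ester may be slow, so that self-condensation or silyl transfer to the phenoxide competes. The fallback is a Baker–Venkataraman sequence that sets out from 10 and 6 and returns at 11. Mild ester cleavage of 10 (Me3SnOH, 1,2-dichloroethane, 80 °C) should give 4-[(tert-butyldimethylsilyl)oxy]-3-(3-methylbut-2-en-1-yl)benzoic acid F3. Esterification of F3 with the phenol of 6 (EDC·HCl, DMAP, CH2Cl2, rt) should give 6-acetyl-2,2-dimethyl-2H-chromen-7-yl 4-[(tert-butyldimethylsilyl)oxy]-3-(3-methylbut-2-en-1-yl)benzoate F4. Treatment of F4 with LiHMDS (THF, −78 to 0 °C) should transfer the aroyl group intramolecularly from oxygen to the acetyl carbon and give 11.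

Further compounds
F1 | step 3 | (E)-1-[2,4-dihydroxy-5-(3-hydroxy-3-methylbut-1-en-1-yl)phenyl]ethanone | CC(=O)c1cc(/C=C/C(C)(C)O)c(O)cc1O
F2 | step 2 | 1-[2,4-dihydroxy-5-(3-methylbut-2-en-1-yl)phenyl]ethanone | CC(=O)c1cc(CC=C(C)C)c(O)cc1O
F3 | step 6 | 4-[(tert-butyldimethylsilyl)oxy]-3-(3-methylbut-2-en-1-yl)benzoic acid | CC(C)=CCc1cc(C(=O)O)ccc1O[Si](C)(C)C(C)(C)C
F4 | step 6 | 6-acetyl-2,2-dimethyl-2H-chromen-7-yl 4-[(tert-butyldimethylsilyl)oxy]-3-(3-methylbut-2-en-1-yl)benzoate | CC(=O)c1cc2C=CC(C)(C)Oc2cc1OC(=O)c1ccc(O[Si](C)(C)C(C)(C)C)c(CC=C(C)C)c1
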